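The runs were generated by integration for an exercise; noise was put on by code.

Take the substrate charged to each flask and write the balance of its last two stations, since the share asked for is a ratio of those two.

| setting | alder | south-west | south | west | north-east |
|---|---|---|---|---|---|
| substrate | 0.90 M | 0.82 M | 0.20 M | 2.5 M | 3.0 M |
| temperature | 90 °C | 90 °C | 60 °C | 130 °C | 50 °C |
| remark | run made earlier |  |  |  |  |
| time |  | 3.0 d | 3.0 d | 3.0 d | 3.0 d |

- alder (time / h: target / %, over-reaction product / %, substrate / %): 2.50: 22.4, 0.2, 5.0; 6.00: 28.1, 4.2, 0; 12.0: 26.6, 9.7, 0; 20.0: 22.6, 16.2, 0.5; 25.0: 21.9, 20.8, 0

(standard deviation of a reading: 1 percentage point)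

* ranking by share of target in all that became target or over-reaction product, from high to low, at 3.0 d (south-west / south / west / north-east)
* the share of target in all that became target or over-reaction product of the flask you put first, at 3.0 d
* the share of target in all that became target or over-reaction product of the flask you put last, at 3.0 d

Among the proposed steps, over-reaction product has one source, so for any feed f into target, with the loss first order as written:

d[target]/dt = f − k[target]
d[over-reaction product]/dt = k[target]

In the alder run, substrate reads 0% at 6.00 h. From there to the last reading, over-reaction product gains 17 percentage points while the two end readings of target average 25.0%, which gives the reading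

k = 0.0349 h⁻¹ at 90 °C.

We carry the burn number, k times the time, 2.52 for south-west, which counts the target lifetimes a run holds. With k held fixed, the share (the selectivity) follows from the feed:

made at once at the start: share = e^(−B)
steady feed: share = (1 − e^(−B))/B

Turn the time first: by hand a longer run raises B and, with either feed, lowers the share, and the alder readings do this, falling from 87.0% at 6.00 h to 51.3% at 25.0 h, the later reading lying between the 41.8% and 66.7% that the two feeds give for that time. Turn the charge next: k as written holds no [substrate], so by hand B stays put, but the alder run shows one charge and leaves this untested. Turn the temperature last: a colder flask should have a smaller k, by an amount the runs do not show. Our own reckoning therefore puts south-west between 8.05% and 36.5% and ranks the flasks from coldest to hottest.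

The forecast gives north-east > south > south-west > west, with 95% first and 0.3% last, and adds: “The north-east/south order is uncertain: if over-reaction were bimolecular, south would win.”

The flasks give north-east > south > south-west > west, with 99.2% first and 0% last, so the forecast's order is right and both its shares lie within their margins.

    intermediate A ⇌ intermediate D (K = 0.320, k = 3.40 h⁻¹, Ea = 111 kJ mol⁻¹, ΔH = 1.00 kJ mol⁻¹)
    intermediate A → intermediate B (k = 0.370 h⁻¹, Ea = 125 kJ mol⁻¹)
    intermediate A ⇌ intermediate C (K = 13.0, k = 0.290 h⁻¹, Ea = 124 kJ mol⁻¹, ΔH = 9.00 kJ mol⁻¹)
    intermediate D → target (k = 1.10 h⁻¹, Ea = 117 kJ mol⁻¹)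
    intermediate B → intermediate E (k = 3.90 h⁻¹, Ea = 100 kJ mol⁻¹)
    substrate ⇌ intermediate A (K = 11.0, k = 1.60 h⁻¹, Ea = 115 kJ mol⁻¹, ΔH = −51.0 kJ mol⁻¹)
    target → over-reaction product (k = 0.0340 h⁻¹, Ea = 112 kJ mol⁻¹)
    intermediate E → target (k = 0.00620 h⁻¹, Ea = 122 kJ mol⁻¹)
    (constants at 90 °C)

North-east's 99.2% is a share in a flask where target stands at 4.16% at the end. The half-life of target by its conversion into over-reaction product alone in north-east is 84 d, long against the 3.0 d of the run, so the burn number there is 0.0248 against 2.52 in south-west.

In the neighbour flask with 1.8 M of substrate, at north-east's temperature and time, k as written holds no [substrate], so the burn number stays 0.0248, and if the feed keeps its shape the share should not move. The computed share is 99.2%.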